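**Retrosynthetic overview**

1. Target ⇐ (3R)-tetra-MOM isoflavanone (MOM removal) ⇐ trans-(3R,4S)-isoflavan-4-ol (buffered oxidation). The C3 stereocentre is α to C4 and benzylic to ring B, so it is configurationally secure only while C4 is an sp3 carbinol; C4 is therefore oxidised last.
2. Ring C ⇐ O1–C8a disconnection: palladium-catalysed intramolecular aryl C–O coupling of the primary C2 hydroxyl with a C8a–Br bond. The bromine sits para to the C6 methyl on ring A, which fixes O1 on C8a and so decides 6-methyl against 8-methyl.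
3. 1,3-Diol ⇐ C3–C4 bond by Evans syn aldol of the ring-B arylacetyl imide with the ring-A bromo aldehyde (sets C3), then LiBH4.
4. Ring-A aldehyde ⇐ symmetric 5-bromo-2-methylresorcinol bis-MOM ether (ortho-lithiation, formylation) ⇐ 2,6-dimethoxytoluene (C–H borylation, bromodeboronation). Ring-B imide ⇐ 4,6-dibromoresorcinol, geranyl bromide, (S)-4-benzyl-2-oxazolidinone.
5. Ring order: rings A and B are bought as benzenes; ring C is the only ring formed (step 12).

Key step: step 12

Remark: ring A is carried as its dimethyl ether through the bromodeboronation, because that step releases HBr in hot aqueous methanol, which aryl MOM ethers would not survive; the MOM groups go on after the bromine. Abbreviations: MOM = methoxymethyl; geranyl = (2E)-3,7-dimethylocta-2,6-dien-1-yl; isoflavan numbering O1, C2, C3, C4, C4a, C5–C8, C8a, ring B primed.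

**Route**

Step 1
Reactants: 1 2,6-dimethoxytoluene
Product: 3 5-bromo-1,3-dimethoxy-2-methylbenzene, via arylboronate 2 (not isolated)
Conditions: B2pin2 (1.0 equiv), [Ir(OMe)(cod)]2 (1 mol %), 4,4'-di-tert-butyl-2,2'-bipyridine (2 mol %), THF, 80 °C; evaporate; CuBr2 (3 equiv), MeOH/H2O 1:1, 80 °C
Reagents that add atoms: copper dibromide, Br[Cu]Br
Why: Iridium-catalysed arene C–H borylation is sterically governed and takes the only ring C–H without an ortho substituent (para to the methyl group), and copper-mediated bromodeboronation then puts bromine on the same carbon while the methyl ethers withstand the HBr that is released.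

Step 2
Reactants: 3 5-bromo-1,3-dimethoxy-2-methylbenzene
Product: 4 5-bromo-2-methylbenzene-1,3-diol
Conditions: BBr3 (3 equiv), CH2Cl2, −78 °C → rt; H2O
Reagents that add atoms: none
Why: BBr3 ether cleavage (Lewis-acid demethylation) frees both phenols and leaves the aryl bromide untouched.

Step 3
Reactants: 4 5-bromo-2-methylbenzene-1,3-diol
Product: 5 5-bromo-1,3-bis(methoxymethoxy)-2-methylbenzene
Conditions: MOMCl (3 equiv), i-Pr2NEt (4 equiv), DMF, 0 °C → rt
Reagents that add atoms: chloromethyl methyl ether, COCCl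
Why: O-Alkylation of the phenols with the α-chloro ether (Williamson-type MOM protection) installs groups that direct the next lithiation and survive base, hydride and palladium.

Step 4
Reactants: 5 5-bromo-1,3-bis(methoxymethoxy)-2-methylbenzene
Product: 8 6-bromo-2,4-bis(methoxymethoxy)-3-methylbenzaldehyde, via aryllithium 6 (not isolated), via lithium aminoalkoxide 7 (not isolated)
Conditions: LiN(i-Pr)2 (1.1 equiv), THF, −78 °C; DMF (2 equiv), −78 °C; H2O
Reagents that add atoms: N,N-dimethylformamide, CN(C)C=O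
Why: Directed ortho-lithiation with a lithium amide (no bromine–lithium exchange) removes the proton flanked by bromine and a MOM ether, the two such sites being equivalent by symmetry, and formylation with DMF at −78 °C (cold enough to prevent loss of LiBr to an aryne) puts the future C4 between C8a–Br and C5–OMOM.

Step 5
Reactants: 9 4,6-dibromoresorcinol
Product: 10 1,5-dibromo-2,4-bis(methoxymethoxy)benzene
Conditions: MOMCl (3 equiv), i-Pr2NEt (4 equiv), DMF, 0 °C → rt
Reagents that add atoms: chloromethyl methyl ether, COCCl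
Why: Williamson-type MOM protection of both phenols, as in step 3.

Step 6
Reactants: 10 1,5-dibromo-2,4-bis(methoxymethoxy)benzene; 11 geranyl bromide
Product: 13 1-bromo-5-geranyl-2,4-bis(methoxymethoxy)benzene, via aryllithium 12 (not isolated)
Conditions: n-BuLi (1.0 equiv), THF, −78 °C; CuBr·SMe2 (10 mol %), 11 (1.2 equiv), −78 → 0 °C
Reagents that add atoms: none
Why: Bromine–lithium exchange on the symmetric dibromide stops after one exchange at −78 °C, and copper-catalysed SN2 allylation of the aryllithium at the primary carbon of geranyl bromide keeps the E olefin.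

Step 7
Reactants: 13 1-bromo-5-geranyl-2,4-bis(methoxymethoxy)benzene
Product: 14 ethyl 2-[5-geranyl-2,4-bis(methoxymethoxy)phenyl]acetate
Conditions: BrZnCH2CO2Et (from ethyl bromoacetate and Zn in THF, 1.5 equiv), Pd2(dba)3 (2 mol %), XPhos (8 mol %), THF, 65 °C
Reagents that add atoms: ethyl bromoacetate, CCOC(=O)CBr (used as its zinc reagent, CCOC(=O)C[Zn]Br)
Why: Palladium-catalysed cross-coupling of the aryl bromide with the Reformatsky zinc enolate (Negishi-type α-arylation of an ester) forms the aryl–CH2 bond under near-neutral conditions that spare the MOM ethers and the diene.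

Step 8
Reactants: 14 ethyl 2-[5-geranyl-2,4-bis(methoxymethoxy)phenyl]acetate
Product: 15 2-[5-geranyl-2,4-bis(methoxymethoxy)phenyl]acetic acid
Conditions: LiOH (3 equiv), THF/MeOH/H2O, rt; cold 1 M HCl to pH 4
Reagents that add atoms: lithium hydroxide, [Li+].[OH-]
Why: Saponification of the ethyl ester, with acidification only to pH 4 in the cold so that the MOM ethers stay on.

Step 9
Reactants: 15 2-[5-geranyl-2,4-bis(methoxymethoxy)phenyl]acetic acid; 16 (S)-4-benzyl-2-oxazolidinone
Product: 18 (4S)-4-benzyl-3-{2-[5-geranyl-2,4-bis(methoxymethoxy)phenyl]acetyl}-1,3-oxazolidin-2-one, via mixed pivalic anhydride 17 (not isolated)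
Conditions: t-BuCOCl (1.1 equiv), Et3N (2.5 equiv), THF, −20 °C; LiCl (1.1 equiv), 16 (1.0 equiv), rt
Reagents that add atoms: none
Why: Mixed-anhydride N-acylation of the oxazolidinone (LiCl/Et3N activation) gives the imide without touching the auxiliary stereocentre.

Step 10
Reactants: 18 (4S)-4-benzyl-3-{2-[5-geranyl-2,4-bis(methoxymethoxy)phenyl]acetyl}-1,3-oxazolidin-2-one; 8 6-bromo-2,4-bis(methoxymethoxy)-3-methylbenzaldehyde
Product: 21 (4S)-4-benzyl-3-{(2S,3S)-3-[6-bromo-2,4-bis(methoxymethoxy)-3-methylphenyl]-2-[5-geranyl-2,4-bis(methoxymethoxy)phenyl]-3-hydroxypropanoyl}-1,3-oxazolidin-2-one, via boron enolate 19 (not isolated), via boron aldolate 20 (not isolated)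
Conditions: Bu2BOTf (1.2 equiv), i-Pr2NEt (1.4 equiv), CH2Cl2, −78 → 0 °C; 8 (1.2 equiv), −78 → 0 °C; pH 7 buffer, MeOH, 30 % H2O2, 0 °C
Reagents that add atoms: none
Why: Evans syn aldol reaction: soft enolisation gives the Z-boron enolate, which adds through a chair Zimmerman–Traxler transition state with the auxiliary carbonyl turned away from the enolate oxygen, so that the aldehyde enters on the face anti to the benzyl group and the (2S,3S) syn adduct should result, whose C2 becomes C3 (R) of the target.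

Step 11
Reactants: 21 the syn aldol adduct
Product: 22 (1S,2R)-1-[6-bromo-2,4-bis(methoxymethoxy)-3-methylphenyl]-2-[5-geranyl-2,4-bis(methoxymethoxy)phenyl]propane-1,3-diol
Conditions: LiBH4 (3 equiv), MeOH (3 equiv), THF, 0 °C
Reagents that add atoms: none
Why: Reductive cleavage of the imide by LiBH4 (hydride attack at the exocyclic carbonyl) gives the 1,3-diol and returns the auxiliary, at a temperature low enough to disfavour retro-aldol cleavage and without base able to epimerise the benzylic C–H.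

Step 12
Reactants: 22 (1S,2R)-1-[6-bromo-2,4-bis(methoxymethoxy)-3-methylphenyl]-2-[5-geranyl-2,4-bis(methoxymethoxy)phenyl]propane-1,3-diol
Product: 23 trans-(3R,4S)-3-[5-geranyl-2,4-bis(methoxymethoxy)phenyl]-5,7-bis(methoxymethoxy)-6-methylchroman-4-ol
Conditions: Pd(OAc)2 (5 mol %), 2-(di-tert-butylphosphino)-1,1'-binaphthyl (6 mol %), Cs2CO3 (1.5 equiv), toluene, 80 °C
Reagents that add atoms: none
Why: Oxidative addition of the C8a–Br bond to zerovalent palladium (formed in situ from Pd(OAc)2 and the phosphine), carbonate-assisted exchange of bromide for the primary C2 alkoxide, and C–O reductive elimination from the seven-membered aryl(alkoxo)palladium chelate form O1–C8a. The closest known reaction type is the Buchwald–Hartwig intramolecular etherification of 3-(2-bromoaryl)propan-1-ols to chromans with bulky di-tert-butyl(biaryl)phosphines and Cs2CO3 in toluene. Ring C closes as a six-membered ring by bond formation at the aryl carbon (the tether C4a–C4–C3–C2–O reaches C8a), and the ring-A bromine fixes O1 on the carbon flanked by C8–H and para to the C6 methyl. No stereocentre is formed: C3 (R) and C4 (S) are carried through, because C3–H is not acidic while C4 is a carbinol, so carbonate and 80 °C are tolerated, and the trans relationship follows from the syn aldol. The step needs chemoselectivity between the two hydroxyls and C–O reductive elimination in preference to β-hydride elimination: only the primary alkoxide can close a six-membered ring (the C4 alkoxide would have to form a four-membered benzoxete), and the bulky electron-rich ligand accelerates reductive elimination.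

Step 13
Reactants: 23 the trans-isoflavan-4-ol
Product: 24 (3R)-3-[5-geranyl-2,4-bis(methoxymethoxy)phenyl]-5,7-bis(methoxymethoxy)-6-methylchroman-4-one
Conditions: Dess–Martin periodinane (1.5 equiv), NaHCO3 (5 equiv), CH2Cl2, 0 °C → rt
Reagents that add atoms: none
Why: Dess–Martin oxidation of the benzylic carbinol over solid NaHCO3 gives the ketone under non-basic, nearly neutral conditions, so the now enolisable C3–H should not be epimerised and the olefins are untouched.

Step 14
Reactants: 24 the tetra-MOM isoflavanone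
Product: 25 (3R)-3-(5-geranyl-2,4-dihydroxyphenyl)-5,7-dihydroxy-6-methylchroman-4-one
Conditions: HCl (1.25 M in MeOH), THF, 0 °C → rt
Reagents that add atoms: none
Why: Acid-catalysed transacetalisation of the four aryl MOM ethers with methanol at or below room temperature frees the phenols under conditions mild enough to limit enolisation at C3 and acid cyclisation of the geranyl chain onto the 4'-hydroxyl.

**Compound list**

1 | 2,6-dimethoxytoluene (1,3-dimethoxy-2-methylbenzene) | COc1cccc(OC)c1C | starting material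
2 | 2-(3,5-dimethoxy-4-methylphenyl)-4,4,5,5-tetramethyl-1,3,2-dioxaborolane | COc1cc(B2OC(C)(C)C(C)(C)O2)cc(OC)c1C | intermediate (not isolated)
3 | 5-bromo-1,3-dimethoxy-2-methylbenzene | COc1cc(Br)cc(OC)c1C | intermediate
4 | 5-bromo-2-methylbenzene-1,3-diol | Cc1c(O)cc(Br)cc1O | intermediate
5 | 5-bromo-1,3-bis(methoxymethoxy)-2-methylbenzene | COCOc1cc(Br)cc(OCOC)c1C | intermediate
6 | [6-bromo-2,4-bis(methoxymethoxy)-3-methylphenyl]lithium | [Li]c1c(Br)cc(OCOC)c(C)c1OCOC | intermediate (not isolated)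
7 | lithium [6-bromo-2,4-bis(methoxymethoxy)-3-methylphenyl](dimethylamino)methanolate | [Li]OC(N(C)C)c1c(Br)cc(OCOC)c(C)c1OCOC | intermediate (not isolated)
8 | 6-bromo-2,4-bis(methoxymethoxy)-3-methylbenzaldehyde | O=Cc1c(Br)cc(OCOC)c(C)c1OCOC | intermediate
9 | 4,6-dibromoresorcinol | Oc1cc(O)c(Br)cc1Br | starting material
10 | 1,5-dibromo-2,4-bis(methoxymethoxy)benzene | COCOc1cc(OCOC)c(Br)cc1Br | intermediate
11 | geranyl bromide | CC(C)=CCC/C(C)=C/CBr | starting material
12 | [5-bromo-2,4-bis(methoxymethoxy)phenyl]lithium | [Li]c1cc(Br)c(OCOC)cc1OCOC | intermediate (not isolated)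
13 | 1-bromo-5-geranyl-2,4-bis(methoxymethoxy)benzene | CC(C)=CCC/C(C)=C/Cc1cc(Br)c(OCOC)cc1OCOC | intermediate
14 | ethyl 2-[5-geranyl-2,4-bis(methoxymethoxy)phenyl]acetate | CC(C)=CCC/C(C)=C/Cc1cc(CC(=O)OCC)c(OCOC)cc1OCOC | intermediate
15 | 2-[5-geranyl-2,4-bis(methoxymethoxy)phenyl]acetic acid | CC(C)=CCC/C(C)=C/Cc1cc(CC(=O)O)c(OCOC)cc1OCOC | intermediate
16 | (S)-4-benzyl-2-oxazolidinone | O=C1N[C@@H](Cc2ccccc2)CO1 | starting material
17 | 2-[5-geranyl-2,4-bis(methoxymethoxy)phenyl]acetic pivalic anhydride | CC(C)=CCC/C(C)=C/Cc1cc(CC(=O)OC(=O)C(C)(C)C)c(OCOC)cc1OCOC | intermediate (not isolated)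
18 | (4S)-4-benzyl-3-{2-[5-geranyl-2,4-bis(methoxymethoxy)phenyl]acetyl}-1,3-oxazolidin-2-one | CC(C)=CCC/C(C)=C/Cc1cc(CC(=O)N2[C@@H](Cc3ccccc3)COC2=O)c(OCOC)cc1OCOC | intermediate
19 | Z-dibutylboron enolate of 18 | CC(C)=CCC/C(C)=C/Cc1cc(/C=C(\OB(CCCC)CCCC)N2[C@@H](Cc3ccccc3)COC2=O)c(OCOC)cc1OCOC | intermediate (not isolated)
20 | O-dibutylboron aldolate of 21 | CC(C)=CCC/C(C)=C/Cc1cc([C@@H]([C@H](OB(CCCC)CCCC)c2c(Br)cc(OCOC)c(C)c2OCOC)C(=O)N2[C@@H](Cc3ccccc3)COC2=O)c(OCOC)cc1OCOC | intermediate (not isolated)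
21 | (4S)-4-benzyl-3-{(2S,3S)-3-[6-bromo-2,4-bis(methoxymethoxy)-3-methylphenyl]-2-[5-geranyl-2,4-bis(methoxymethoxy)phenyl]-3-hydroxypropanoyl}-1,3-oxazolidin-2-one | CC(C)=CCC/C(C)=C/Cc1cc([C@@H]([C@H](O)c2c(Br)cc(OCOC)c(C)c2OCOC)C(=O)N2[C@@H](Cc3ccccc3)COC2=O)c(OCOC)cc1OCOC | intermediate
22 | (1S,2R)-1-[6-bromo-2,4-bis(methoxymethoxy)-3-methylphenyl]-2-[5-geranyl-2,4-bis(methoxymethoxy)phenyl]propane-1,3-diol | CC(C)=CCC/C(C)=C/Cc1cc([C@@H]([C@H](O)c2c(Br)cc(OCOC)c(C)c2OCOC)CO)c(OCOC)cc1OCOC | intermediate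
23 | trans-(3R,4S)-3-[5-geranyl-2,4-bis(methoxymethoxy)phenyl]-5,7-bis(methoxymethoxy)-6-methylchroman-4-ol | CC(C)=CCC/C(C)=C/Cc1cc([C@@H]2COc3cc(OCOC)c(C)c(OCOC)c3[C@H]2O)c(OCOC)cc1OCOC | intermediate
24 | (3R)-3-[5-geranyl-2,4-bis(methoxymethoxy)phenyl]-5,7-bis(methoxymethoxy)-6-methylchroman-4-one | CC(C)=CCC/C(C)=C/Cc1cc([C@@H]2COc3cc(OCOC)c(C)c(OCOC)c3C2=O)c(OCOC)cc1OCOC | intermediate
25 | (3R)-3-(5-geranyl-2,4-dihydroxyphenyl)-5,7-dihydroxy-6-methylchroman-4-one (CNP0348256.1) | CC(C)=CCC/C(C)=C/Cc1cc([C@@H]2COc3cc(O)c(C)c(O)c3C2=O)c(O)cc1O | target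

**Step count and risks**

Total steps: 14. Longest linear sequence: 10 steps (steps 5–9, then 10–14); the ring-A branch (steps 1–4) joins at step 10.

Steps most likely to fail:

1. Step 12 (key step). β-Hydride elimination from a palladium alkoxide, which would oxidise a carbinol and reduce the C–Br bond, or sequestration of the catalyst as a five-membered palladacycle with the C4 alkoxide, could outrun C–O reductive elimination. Fallback, from 22 back to 23, with the polarity of the closure reversed: both hydroxyls of 22 are deprotonated with n-BuLi (2 equiv, THF, −78 °C), bromine is exchanged for lithium with t-BuLi (2 equiv), and the aryllithium is trapped with B(OMe)3 and oxidised with H2O2/NaOH to the phenol (1S,2R)-1-[6-hydroxy-2,4-bis(methoxymethoxy)-3-methylphenyl]-2-[5-geranyl-2,4-bis(methoxymethoxy)phenyl]propane-1,3-diol F1. Mitsunobu closure (PPh3, DIAD, THF, 0 °C) of the phenol onto the primary alcohol then forms O1–C2 and gives 23; O1 is still on C8a because it replaces the bromine.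

2. Step 10. Addition of the conjugated boron enolate to the doubly ortho-substituted, electron-rich aldehyde may be slow, and the aldolate may revert during work-up. Fallback, from 18 back to 22 and 24, with the C4–C4a bond made instead of C3–C4:
   - Chelate-controlled Evans alkylation of 18 (NaN(SiMe3)2, THF, −78 °C; (triisopropylsiloxy)methyl chloride) should give (4S)-4-benzyl-3-{(2R)-2-[5-geranyl-2,4-bis(methoxymethoxy)phenyl]-3-[(triisopropylsilyl)oxy]propanoyl}-1,3-oxazolidin-2-one F2. The electrophile enters on the face opposite to that of the boron aldol, but the new carbon becomes C2 and the imide carbonyl becomes C4, so the C3 configuration is the same.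
   - LiBH4 gives (2S)-2-[5-geranyl-2,4-bis(methoxymethoxy)phenyl]-3-[(triisopropylsilyl)oxy]propan-1-ol F3, and buffered Dess–Martin oxidation gives (2R)-2-[5-geranyl-2,4-bis(methoxymethoxy)phenyl]-3-[(triisopropylsilyl)oxy]propanal F4, used at once.
   - Aryllithium 6 (from 5 as in step 4), transmetallated with CeCl3 to suppress enolisation, adds at −78 °C to give (2R)-1-[6-bromo-2,4-bis(methoxymethoxy)-3-methylphenyl]-2-[5-geranyl-2,4-bis(methoxymethoxy)phenyl]-3-[(triisopropylsilyl)oxy]propan-1-ol F5 as a mixture of carbinol epimers.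
   - Bu4NF gives 22 together with its epimer (1R,2R)-1-[6-bromo-2,4-bis(methoxymethoxy)-3-methylphenyl]-2-[5-geranyl-2,4-bis(methoxymethoxy)phenyl]propane-1,3-diol F6. Under the conditions of step 12, F6 gives cis-(3R,4R)-3-[5-geranyl-2,4-bis(methoxymethoxy)phenyl]-5,7-bis(methoxymethoxy)-6-methylchroman-4-ol F7, which step 13 converts into the same ketone 24.

3. Step 14. Acid-promoted enolisation at C3 (erosion of enantiopurity) and cyclisation of the geranyl olefin onto the freed 4'-hydroxyl may compete with the slower MOM cleavages. Fallback, from 24 to 25, through a protecting-group exchange without protic acid: Et3SiOTf and 2,2'-bipyridyl (CH2Cl2, 0 °C → rt) convert the four aryl MOM ethers directly into aryl silyl ethers, giving (3R)-3-[5-geranyl-2,4-bis(triethylsilyloxy)phenyl]-6-methyl-5,7-bis(triethylsilyloxy)chroman-4-one F8. Et3N·3HF in THF at 0 °C then frees the phenols to give 25.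

**Further compounds**

F1 | step 12 | (1S,2R)-1-[6-hydroxy-2,4-bis(methoxymethoxy)-3-methylphenyl]-2-[5-geranyl-2,4-bis(methoxymethoxy)phenyl]propane-1,3-diol | CC(C)=CCC/C(C)=C/Cc1cc([C@@H]([C@H](O)c2c(O)cc(OCOC)c(C)c2OCOC)CO)c(OCOC)cc1OCOC
F2 | step 10 | (4S)-4-benzyl-3-{(2R)-2-[5-geranyl-2,4-bis(methoxymethoxy)phenyl]-3-[(triisopropylsilyl)oxy]propanoyl}-1,3-oxazolidin-2-one | CC(C)=CCC/C(C)=C/Cc1cc([C@@H](C(=O)N2[C@@H](Cc3ccccc3)COC2=O)CO[Si](C(C)C)(C(C)C)C(C)C)c(OCOC)cc1OCOC
F3 | step 10 | (2S)-2-[5-geranyl-2,4-bis(methoxymethoxy)phenyl]-3-[(triisopropylsilyl)oxy]propan-1-ol | CC(C)=CCC/C(C)=C/Cc1cc([C@@H](CO)CO[Si](C(C)C)(C(C)C)C(C)C)c(OCOC)cc1OCOC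
F4 | step 10 | (2R)-2-[5-geranyl-2,4-bis(methoxymethoxy)phenyl]-3-[(triisopropylsilyl)oxy]propanal | CC(C)=CCC/C(C)=C/Cc1cc([C@@H](C=O)CO[Si](C(C)C)(C(C)C)C(C)C)c(OCOC)cc1OCOC
F5 | step 10 | (2R)-1-[6-bromo-2,4-bis(methoxymethoxy)-3-methylphenyl]-2-[5-geranyl-2,4-bis(methoxymethoxy)phenyl]-3-[(triisopropylsilyl)oxy]propan-1-ol, carbinol epimers | CC(C)=CCC/C(C)=C/Cc1cc([C@@H](C(O)c2c(Br)cc(OCOC)c(C)c2OCOC)CO[Si](C(C)C)(C(C)C)C(C)C)c(OCOC)cc1OCOC
F6 | step 10 | (1R,2R)-1-[6-bromo-2,4-bis(methoxymethoxy)-3-methylphenyl]-2-[5-geranyl-2,4-bis(methoxymethoxy)phenyl]propane-1,3-diol | CC(C)=CCC/C(C)=C/Cc1cc([C@@H]([C@@H](O)c2c(Br)cc(OCOC)c(C)c2OCOC)CO)c(OCOC)cc1OCOC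
F7 | step 10 | cis-(3R,4R)-3-[5-geranyl-2,4-bis(methoxymethoxy)phenyl]-5,7-bis(methoxymethoxy)-6-methylchroman-4-ol | CC(C)=CCC/C(C)=C/Cc1cc([C@@H]2COc3cc(OCOC)c(C)c(OCOC)c3[C@@H]2O)c(OCOC)cc1OCOC
F8 | step 14 | (3R)-3-[5-geranyl-2,4-bis(triethylsilyloxy)phenyl]-6-methyl-5,7-bis(triethylsilyloxy)chroman-4-one | CC(C)=CCC/C(C)=C/Cc1cc([C@@H]2COc3cc(O[Si](CC)(CC)CC)c(C)c(O[Si](CC)(CC)CC)c3C2=O)c(O[Si](CC)(CC)CC)cc1O[Si](CC)(CC)CC
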